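**Retrosynthetic overview**
1. Target 15 ← 7,3'-di-O-MOM ether 14 (acid MOM removal) ← 5-O-prenyl ether 11, by an aromatic Claisen–Cope relay O5 → C6 → C8 promoted by Eu(fod)3, tris(6,6,7,7,8,8,8-heptafluoro-2,2-dimethyl-3,5-octanedionato)europium. The relay forms the C8–CH2 bond and closes no ring.
2. 11 ← 5-OH chromenoflavone 9 ← 8. The 2,2-dimethylpyran ring on ring B is closed at C5' by propargyl ether Claisen rearrangement and oxa-6π electrocyclisation of the 4'-O-(1,1-dimethylpropargyl) ether 6.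
3. 6 ← 7-O-MOM-luteolin 4 ← luteolin 1 through a catechol ketal. Rings A, B and C come with luteolin, so the pyran ring is the only ring formed.
4. Feature carrying the strategy: in ring A the chelated O5 (peri to the C4 carbonyl) is the last oxygen to be alkylated, and C8 is para to C5. C8 is reached by two [3,3] shifts through C6, the only ortho carbon that is not the ring-fusion carbon C4a.

Key step: step 8

Assumption: the target has no stereocentre and no stereogenic double bond, so nothing has to be controlled stereochemically; the sp3 carbons that appear in intermediates 12 and 13 are lost on aromatisation.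

**Step 1**
Reactants: 1 luteolin
Product: 2 3',4'-O-diphenylmethylene-luteolin
Conditions: Ph2CCl2, Ph2O, 175 °C
Reagents that add atoms: dichlorodiphenylmethane, ClC(Cl)(c1ccccc1)c1ccccc1
Why: Catechol ketalisation is selective because only the adjacent 3'- and 4'-hydroxyls can close a five-membered 1,3-benzodioxole, the 5- and 7-hydroxyls being meta to each other.

**Step 2**
Reactants: 2 3',4'-O-diphenylmethylene-luteolin
Product: 3 7-O-MOM-3',4'-O-diphenylmethylene-luteolin
Conditions: MOMCl (1.2 equiv), K2CO3, acetone, rt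
Reagents that add atoms: chloromethyl methyl ether, COCCl
Why: Williamson-type O-alkylation should take the acidic, unhindered 7-OH, while the 5-OH stays locked in its hydrogen bond to the C4 carbonyl.

**Step 3**
Reactants: 3 7-O-MOM-3',4'-O-diphenylmethylene-luteolin
Product: 4 7-O-MOM-luteolin
Conditions: H2 (1 atm), 10% Pd/C, THF/MeOH, rt
Reagents that add atoms: none
Why: Hydrogenolysis of the two doubly benzylic C–O bonds of the ketal should free the catechol and leave the MOM ether and the C2=C3 bond of the flavone (a vinylogous ester, inert at one atmosphere) untouched.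

**Step 4**
Reactants: 4 7-O-MOM-luteolin; 5 3-chloro-3-methylbut-1-yne
Product: 6 4'-O-(2-methylbut-3-yn-2-yl)-7-O-MOM-luteolin
Conditions: K2CO3 (1.2 equiv), KI, CuI (cat.), DMF, 60 °C, Ar
Reagents that add atoms: none
Why: Copper-assisted propargylic O-alkylation with one equivalent of base should take the 4'-phenoxide, the more acidic catechol oxygen because it is conjugated through C2=C3 with the C4 carbonyl; the 3'-OH is less acidic and the 5-OH is chelated.

**Step 5**
Reactants: 6 4'-O-(2-methylbut-3-yn-2-yl)-7-O-MOM-luteolin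
Product: 8 5-hydroxy-2-(8-hydroxy-2,2-dimethyl-2H-chromen-6-yl)-7-(methoxymethoxy)chromen-4-one, via ortho-allenyl phenol 7 (not isolated)
Conditions: PhNEt2, 180 °C, Ar
Reagents that add atoms: none
Why: Aryl propargyl ether Claisen rearrangement can go only to C5', since C3' carries oxygen; the resulting allenyl phenol 7 should undergo a 1,5-hydrogen shift and oxa-6π electrocyclisation to close the 2,2-dimethyl-2H-pyran ring.

**Step 6**
Reactants: 8 5-hydroxy-2-(8-hydroxy-2,2-dimethyl-2H-chromen-6-yl)-7-(methoxymethoxy)chromen-4-one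
Product: 9 5-hydroxy-7-(methoxymethoxy)-2-[8-(methoxymethoxy)-2,2-dimethyl-2H-chromen-6-yl]chromen-4-one
Conditions: MOMCl (1.3 equiv), K2CO3, acetone, rt
Reagents that add atoms: chloromethyl methyl ether, COCCl
Why: Williamson-type O-alkylation should cap the free 3'-OH and leave the chelated 5-OH, which needs more forcing conditions, as the only remaining hydroxyl.

**Step 7**
Reactants: 9 5-hydroxy-7-(methoxymethoxy)-2-[8-(methoxymethoxy)-2,2-dimethyl-2H-chromen-6-yl]chromen-4-one; 10 prenyl bromide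
Product: 11 7-(methoxymethoxy)-2-[8-(methoxymethoxy)-2,2-dimethyl-2H-chromen-6-yl]-5-(3-methylbut-2-enyloxy)chromen-4-one
Conditions: K2CO3, 18-crown-6 (cat.), acetone, reflux
Reagents that add atoms: none
Why: With every other hydroxyl capped, forcing Williamson etherification (SN2 at the primary allylic carbon, excess bromide) should O-alkylate the chelated 5-OH.

**Step 8**
Reactants: 11 7-(methoxymethoxy)-2-[8-(methoxymethoxy)-2,2-dimethyl-2H-chromen-6-yl]-5-(3-methylbut-2-enyloxy)chromen-4-one
Product: 14 5-hydroxy-7-(methoxymethoxy)-2-[8-(methoxymethoxy)-2,2-dimethyl-2H-chromen-6-yl]-8-(3-methylbut-2-enyl)chromen-4-one, via C6 tert-allyl dienone 12 (not isolated), via C8 prenyl dienone 13 (not isolated)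
Conditions: Eu(fod)3 (10 mol %), NaHCO3, PhCl, 85 °C
Reagents that add atoms: none
Why: Eu(fod)3 binds the C4 carbonyl and the O5 ether oxygen and so accelerates the aromatic Claisen [3,3] shift, which can deliver the allyl unit only to C6 because the other ortho carbon, C4a, is the ring-fusion carbon; this gives cyclohexadienone 12 with an inverted 1,1-dimethylallyl group. That tertiary allyl group is squeezed between the C5 carbonyl and the C7 OMOM group, so a Cope [3,3] shift across C7 to C8 (dienone 13, normal prenyl connectivity restored) should outrun enolisation, and enolisation of 13 then returns the aromatic ring with the chelated 5-OH. The closest known reaction type is the europium-catalysed para-Claisen–Cope rearrangement of 5-O-prenyl flavonoids to 8-C-prenyl flavonoids. No ring is closed and no lasting stereocentre is formed; the sp3 carbons C6 of 12 and C8 of 13 are racemic and are erased on aromatisation. The step needs C8-prenyl in preference to arrest as the C6-(1,1-dimethylallyl) phenol or ionisation back to 9; the steric compression at C6, the capped 7-oxygen (no free phenol to trap the prenyl unit as a chroman) and the NaHCO3 buffer, which holds back acid-promoted ionisation and MOM loss, should secure this.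

**Step 9**
Reactants: 14 5-hydroxy-7-(methoxymethoxy)-2-[8-(methoxymethoxy)-2,2-dimethyl-2H-chromen-6-yl]-8-(3-methylbut-2-enyl)chromen-4-one
Product: 15 5,7-dihydroxy-2-(8-hydroxy-2,2-dimethyl-2H-chromen-6-yl)-8-(3-methylbut-2-enyl)chromen-4-one
Conditions: 3 M aq HCl, MeOH, 50 °C
Reagents that add atoms: none
Why: Acid-catalysed acetal exchange with methanol should remove both phenolic MOM groups under conditions dilute and mild enough to spare the prenyl and chromene double bonds.

**Compound list**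
1 | luteolin | O=c1cc(-c2ccc(O)c(O)c2)oc2cc(O)cc(O)c12 | starting material
2 | 3',4'-O-diphenylmethylene-luteolin, 2-(2,2-diphenyl-1,3-benzodioxol-5-yl)-5,7-dihydroxychromen-4-one | O=c1cc(-c2ccc3c(c2)OC(c2ccccc2)(c2ccccc2)O3)oc2cc(O)cc(O)c12 | intermediate
3 | 7-O-MOM-3',4'-O-diphenylmethylene-luteolin | O=c1cc(-c2ccc3c(c2)OC(c2ccccc2)(c2ccccc2)O3)oc2cc(OCOC)cc(O)c12 | intermediate
4 | 7-O-MOM-luteolin, 2-(3,4-dihydroxyphenyl)-5-hydroxy-7-(methoxymethoxy)chromen-4-one | O=c1cc(-c2ccc(O)c(O)c2)oc2cc(OCOC)cc(O)c12 | intermediate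
5 | 3-chloro-3-methylbut-1-yne | CC(C)(Cl)C#C | starting material
6 | 4'-O-(2-methylbut-3-yn-2-yl)-7-O-MOM-luteolin | O=c1cc(-c2ccc(OC(C)(C)C#C)c(O)c2)oc2cc(OCOC)cc(O)c12 | intermediate
7 | ortho-allenyl phenol, 2-[3,4-dihydroxy-5-(3-methylbuta-1,2-dienyl)phenyl]-5-hydroxy-7-(methoxymethoxy)chromen-4-one | O=c1cc(-c2cc(O)c(O)c(C=C=C(C)C)c2)oc2cc(OCOC)cc(O)c12 | intermediate
8 | 5-hydroxy-2-(8-hydroxy-2,2-dimethyl-2H-chromen-6-yl)-7-(methoxymethoxy)chromen-4-one | O=c1cc(-c2cc(O)c3c(c2)C=CC(C)(C)O3)oc2cc(OCOC)cc(O)c12 | intermediate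
9 | 5-hydroxy-7-(methoxymethoxy)-2-[8-(methoxymethoxy)-2,2-dimethyl-2H-chromen-6-yl]chromen-4-one | O=c1cc(-c2cc(OCOC)c3c(c2)C=CC(C)(C)O3)oc2cc(OCOC)cc(O)c12 | intermediate
10 | prenyl bromide, 1-bromo-3-methylbut-2-ene | CC(C)=CCBr | starting material
11 | 5-O-prenyl-7,3'-di-O-MOM chromenoflavone, 7-(methoxymethoxy)-2-[8-(methoxymethoxy)-2,2-dimethyl-2H-chromen-6-yl]-5-(3-methylbut-2-enyloxy)chromen-4-one | CC(C)=CCOc1cc(OCOC)cc2oc(-c3cc(OCOC)c4c(c3)C=CC(C)(C)O4)cc(=O)c12 | intermediate
12 | C6 tert-allyl dienone, 7-(methoxymethoxy)-2-[8-(methoxymethoxy)-2,2-dimethyl-2H-chromen-6-yl]-6-(2-methylbut-3-en-2-yl)-6H-chromene-4,5-dione (racemic at C6) | C=CC(C)(C)C1C(OCOC)=CC2=C(C1=O)C(=O)C=C(c1cc(OCOC)c3c(c1)C=CC(C)(C)O3)O2 | intermediate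
13 | C8 prenyl dienone, 7-(methoxymethoxy)-2-[8-(methoxymethoxy)-2,2-dimethyl-2H-chromen-6-yl]-8-(3-methylbut-2-enyl)-8H-chromene-4,5-dione (racemic at C8) | CC(C)=CCC1C(OCOC)=CC(=O)C2=C1OC(c1cc(OCOC)c3c(c1)C=CC(C)(C)O3)=CC2=O | intermediate
14 | 7,3'-di-O-MOM target, 5-hydroxy-7-(methoxymethoxy)-2-[8-(methoxymethoxy)-2,2-dimethyl-2H-chromen-6-yl]-8-(3-methylbut-2-enyl)chromen-4-one | CC(C)=CCc1c(OCOC)cc(O)c2c(=O)cc(-c3cc(OCOC)c4c(c3)C=CC(C)(C)O4)oc12 | intermediate
15 | 5,7-dihydroxy-2-(8-hydroxy-2,2-dimethyl-2H-chromen-6-yl)-8-(3-methylbut-2-enyl)chromen-4-one | CC(C)=CCc1c(O)cc(O)c2c(=O)cc(-c3cc(O)c4c(c3)C=CC(C)(C)O4)oc12 | target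

**Step count and risks**
Total step count: 9. Longest linear sequence: 9 steps, from luteolin 1.

Steps most likely to fail:

1. Step 8. The cascade may stop after the first shift, with enolisation to the C6-(1,1-dimethylallyl) phenol, or the Lewis acid may ionise the allyl ether and return the 5-OH compound. Fallback by cross-coupling, setting out from 9 and coming back at 15:
   - The chelated 5-OH of 9 would be capped with NaH and MOMCl in DMF to give 5,7-bis(methoxymethoxy)-2-[8-(methoxymethoxy)-2,2-dimethyl-2H-chromen-6-yl]chromen-4-one F1.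
   - Iodination with N-iodosuccinimide in DMF at room temperature in the dark should go to C8, the position favoured in 5,7-dialkoxyflavones, to give the 8-iodo compound 8-iodo-5,7-bis(methoxymethoxy)-2-[8-(methoxymethoxy)-2,2-dimethyl-2H-chromen-6-yl]chromen-4-one F2.
   - Stille coupling of F2 with tributyl(3-methylbut-2-enyl)stannane and Pd(PPh3)4 in DMF at 90 °C should give 5,7-bis(methoxymethoxy)-2-[8-(methoxymethoxy)-2,2-dimethyl-2H-chromen-6-yl]-8-(3-methylbut-2-enyl)chromen-4-one F3.
   - Dilute HCl in methanol should then remove all three MOM groups to give 15.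

2. Step 4. Discrimination between the 3'- and 4'-oxygens by the hindered tertiary electrophile may be incomplete, with double alkylation, slow substitution or copper-promoted oxidation of the free catechol. Fallback by a benzyl relay, setting out from 4 and coming back at 9:
   - Selective benzylation of the more acidic 4'-OH (BnBr, NaHCO3, NaI, DMF, 40 °C) would give 4'-O-benzyl-7-O-MOM-luteolin F4.
   - MOMCl and K2CO3 in acetone would cap the 3'-OH to give 4'-O-benzyl-3',7-di-O-MOM-luteolin F5.
   - Hydrogenolysis (H2, Pd/C) would free the 4'-OH to give 3',7-di-O-MOM-luteolin F6, in which the 4'-OH is the only unchelated hydroxyl.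
   - Propargylation with excess 5 (DBU, catalytic CuCl2·2H2O, MeCN, 0 °C) then has no selectivity to meet and should give 4'-O-(2-methylbut-3-yn-2-yl)-3',7-di-O-MOM-luteolin F7.
   - Heating F7 in PhNEt2 at 180 °C should give 9 directly by the same Claisen rearrangement and electrocyclisation.

3. Step 9. Acid may cyclise the C8 prenyl group onto the freed 7-OH to form a chroman, or add methanol or HCl to the prenyl or chromene double bond, in competition with MOM removal. Fallback by a switch to base-labile acetates before the prenyl group is present, setting out from 9 and coming back at 15: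
   - HCl in methanol on 9 would give the triol 5,7-dihydroxy-2-(8-hydroxy-2,2-dimethyl-2H-chromen-6-yl)chromen-4-one F8.
   - Ac2O (2.2 equiv) in pyridine at 0 °C should acetylate the 7- and 3'-hydroxyls and spare the chelated 5-OH, giving the 7,3'-diacetate F9.
   - Mitsunobu etherification with 3-methylbut-2-en-1-ol, PPh3 and diisopropyl azodicarboxylate in THF would give the 5-O-prenyl 7,3'-diacetate F10 without base that would cleave the acetates.
   - Eu(fod)3 in PhCl at 85 °C should give the 8-C-prenyl 7,3'-diacetate F11 by the same Claisen–Cope relay.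
   - K2CO3 in methanol at room temperature should remove the acetates and give 15 with no acid exposure of the prenyl group.

**Further compounds**
F1 | step 8 | 5,7-bis(methoxymethoxy)-2-[8-(methoxymethoxy)-2,2-dimethyl-2H-chromen-6-yl]chromen-4-one | O=c1cc(-c2cc(OCOC)c3c(c2)C=CC(C)(C)O3)oc2cc(OCOC)cc(OCOC)c12
F2 | step 8 | 8-iodo-5,7-bis(methoxymethoxy)-2-[8-(methoxymethoxy)-2,2-dimethyl-2H-chromen-6-yl]chromen-4-one | O=c1cc(-c2cc(OCOC)c3c(c2)C=CC(C)(C)O3)oc2c(I)c(OCOC)cc(OCOC)c12
F3 | step 8 | 5,7-bis(methoxymethoxy)-2-[8-(methoxymethoxy)-2,2-dimethyl-2H-chromen-6-yl]-8-(3-methylbut-2-enyl)chromen-4-one | O=c1cc(-c2cc(OCOC)c3c(c2)C=CC(C)(C)O3)oc2c(CC=C(C)C)c(OCOC)cc(OCOC)c12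
F4 | step 4 | 4'-O-benzyl-7-O-MOM-luteolin | O=c1cc(-c2ccc(OCc3ccccc3)c(O)c2)oc2cc(OCOC)cc(O)c12
F5 | step 4 | 4'-O-benzyl-3',7-di-O-MOM-luteolin | O=c1cc(-c2ccc(OCc3ccccc3)c(OCOC)c2)oc2cc(OCOC)cc(O)c12
F6 | step 4 | 3',7-di-O-MOM-luteolin | O=c1cc(-c2ccc(O)c(OCOC)c2)oc2cc(OCOC)cc(O)c12
F7 | step 4 | 4'-O-(2-methylbut-3-yn-2-yl)-3',7-di-O-MOM-luteolin | O=c1cc(-c2ccc(OC(C)(C)C#C)c(OCOC)c2)oc2cc(OCOC)cc(O)c12
F8 | step 9 | 5,7-dihydroxy-2-(8-hydroxy-2,2-dimethyl-2H-chromen-6-yl)chromen-4-one | O=c1cc(-c2cc(O)c3c(c2)C=CC(C)(C)O3)oc2cc(O)cc(O)c12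
F9 | step 9 | 7-acetoxy-2-(8-acetoxy-2,2-dimethyl-2H-chromen-6-yl)-5-hydroxychromen-4-one | O=c1cc(-c2cc(OC(C)=O)c3c(c2)C=CC(C)(C)O3)oc2cc(OC(C)=O)cc(O)c12
F10 | step 9 | 7-acetoxy-2-(8-acetoxy-2,2-dimethyl-2H-chromen-6-yl)-5-(3-methylbut-2-enyloxy)chromen-4-one | CC(C)=CCOc1cc(OC(C)=O)cc2oc(-c3cc(OC(C)=O)c4c(c3)C=CC(C)(C)O4)cc(=O)c12
F11 | step 9 | 7-acetoxy-2-(8-acetoxy-2,2-dimethyl-2H-chromen-6-yl)-5-hydroxy-8-(3-methylbut-2-enyl)chromen-4-one | CC(C)=CCc1c(OC(C)=O)cc(O)c2c(=O)cc(-c3cc(OC(C)=O)c4c(c3)C=CC(C)(C)O4)oc12
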